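**Retrosynthetic overview**

1. The ten-membered ring is closed last at C6–C7: an intramolecular umpolung (Pd/InI) allylation of an α,β-epoxy aldehyde by a butenolide-bound allylic isobutyrate sets C6 and C7 and converts the butenolide into the α-methylene-γ-lactone.
2. The C4–C5 epoxide comes from a Sharpless epoxidation of the geraniol-type allylic alcohol; the two isobutyryl groups are installed together (one is the C9 ester of the target, the other the C13 leaving group).
3. The C8–C9 bond and the first two stereocentres come from an organocatalytic, anti-selective direct vinylogous aldol addition of 3-(hydroxymethyl)furan-2(5H)-one to a geraniol-derived (2E,6E)-enal.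
4. Building blocks: geraniol (C1–C6, C9, C10, C14, C15) and furan-3-ylmethanol (C7, C8, C11–C13).
5. Ring order: furanone → oxirane → cyclodecene.

Assumption: atom labels follow germacrane numbering, and the facial sense of the squaramide catalyst in step 5 is taken by analogy with its known aldol chemistry (the quinidine-derived quasi-enantiomer would be used if a test run showed the opposite sense).

**Route**

Step 1
Reactants: 1 geraniol, (2E)-3,7-dimethylocta-2,6-dien-1-ol
Product: 2 tert-butyl{[(2E)-3,7-dimethylocta-2,6-dien-1-yl]oxy}dimethylsilane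
Conditions: TBSCl, imidazole, DMF, 0 °C → rt
Reagents that add atoms: tert-butyldimethylsilyl chloride, CC(C)(C)[Si](C)(C)Cl
Why: Imidazole-mediated silyl ether formation masks the future C6 oxygen through the oxidation, aldol and acylation steps; no stereocentre is formed.

Step 2
Reactants: 2 tert-butyl{[(2E)-3,7-dimethylocta-2,6-dien-1-yl]oxy}dimethylsilane
Product: 4 (2E,6E)-8-{[tert-butyl(dimethyl)silyl]oxy}-2,6-dimethylocta-2,6-dienal, via allylic alcohol 3 (not isolated)
Conditions: SeO2 (10 mol%), salicylic acid (10 mol%), t-BuOOH (3 equiv), CH2Cl2, rt; then MnO2, CH2Cl2, rt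
Reagents that add atoms: tert-butyl hydroperoxide, CC(C)(C)OO (oxygen source, relayed by catalytic SeO2, O=[Se]=O)
Why: Riley-type SeO2 allylic oxidation (ene reaction, then [2,3]-sigmatropic shift) is selective for the E-methyl of the more electron-rich terminal alkene and keeps the E geometry, and MnO2 then takes the allylic alcohol to the enal.

Step 3
Reactants: 5 furan-3-ylmethanol
Product: 8 [2-(trimethylsilyl)furan-3-yl]methanol, via dilithio alkoxide 6 (not isolated), via bis-silyl furan 7 (not isolated)
Conditions: n-BuLi (2.2 equiv), THF, −78 → 0 °C; TMSCl (2.3 equiv), −78 °C → rt; K2CO3 (cat.), MeOH, rt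
Reagents that add atoms: chlorotrimethylsilane, C[Si](C)(C)Cl
Why: The lithium alkoxide directs the second lithiation to the adjacent furan C2 (directed ortho-metalation), both lithiated sites are silylated, and mild methanolysis removes only the O-silyl group.

Step 4
Reactants: 8 [2-(trimethylsilyl)furan-3-yl]methanol
Product: 10 3-(hydroxymethyl)furan-2(5H)-one, via β,γ-unsaturated lactone 9 (not isolated)
Conditions: AcOOH, NaOAc, CH2Cl2, 0 °C → rt; then Et3N (cat.)
Reagents that add atoms: peracetic acid, CC(=O)OO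
Why: Peracid oxidation of a 2-silylfuran puts the carbonyl on the silicon-bearing carbon by ipso attack and loss of silicon, and amine-catalysed double-bond migration gives the conjugated butenolide.

Step 5
Reactants: 4 (2E,6E)-8-{[tert-butyl(dimethyl)silyl]oxy}-2,6-dimethylocta-2,6-dienal, 10 3-(hydroxymethyl)furan-2(5H)-one
Product: 11 (5R)-5-[(1S,2E,6E)-8-{[tert-butyl(dimethyl)silyl]oxy}-1-hydroxy-2,6-dimethylocta-2,6-dien-1-yl]-3-(hydroxymethyl)furan-2(5H)-one
Conditions: quinine-derived squaramide 3-{[3,5-bis(trifluoromethyl)phenyl]amino}-4-{[(8α,9S)-6′-methoxycinchonan-9-yl]amino}cyclobut-3-ene-1,2-dione (10 mol%), 10 (1.5 equiv), CH2Cl2, −20 °C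
Reagents that add atoms: none
Why: Proposed new method: a direct vinylogous aldol addition of an unprotected 3-substituted butenolide to an α-branched enal under bifunctional amine–squaramide catalysis, in which the quinuclidine nitrogen reversibly deprotonates C5 of 10 to an ammonium-bound 2-oxidofuran while the squaramide N–H pair binds and orients the aldehyde, so that the γ-carbon attacks the carbonyl (1,2-addition) through an open hydrogen-bonded transition state that keeps the butenolide ring anti to the bulky alkenyl residue and sets C8 (R) and C9 (S) in the anti relationship; the closest known reaction is the anti-selective amine–squaramide or amine–thiourea catalysed direct vinylogous aldol addition of unsubstituted furan-2(5H)-one to aromatic aldehydes, which has not been shown with a 3-(hydroxymethyl) donor or an α-branched aliphatic enal.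

Step 6
Reactants: 11 (5R)-5-[(1S,2E,6E)-8-{[tert-butyl(dimethyl)silyl]oxy}-1-hydroxy-2,6-dimethylocta-2,6-dien-1-yl]-3-(hydroxymethyl)furan-2(5H)-one
Product: 12 {(5R)-5-[(1S,2E,6E)-8-{[tert-butyl(dimethyl)silyl]oxy}-2,6-dimethyl-1-[(2-methylpropanoyl)oxy]octa-2,6-dien-1-yl]-2-oxo-2,5-dihydrofuran-3-yl}methyl 2-methylpropanoate
Conditions: i-PrCOCl (2.5 equiv), pyridine, CH2Cl2, −20 → 0 °C
Reagents that add atoms: 2-methylpropanoyl chloride, CC(C)C(Cl)=O
Why: Pyridine-mediated O-acylation esterifies both hydroxyls, which installs the C9 isobutyrate of the target and turns the allylic CH2OH into the leaving group for ring closure, while the weak base and low temperature avoid γ-deprotonation and β-elimination of the butenolide; no stereocentre is touched.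

Step 7
Reactants: 12 the bis-isobutyrate silyl ether
Product: 13 {(5R)-5-[(1S,2E,6E)-8-hydroxy-2,6-dimethyl-1-[(2-methylpropanoyl)oxy]octa-2,6-dien-1-yl]-2-oxo-2,5-dihydrofuran-3-yl}methyl 2-methylpropanoate
Conditions: HF·pyridine, pyridine, THF, 0 °C
Reagents that add atoms: none
Why: Buffered fluoride cleavage of the primary silyl ether (Si–F bond formation) frees the allylic alcohol without touching the esters or the lactone.

Step 8
Reactants: 13 the allylic alcohol
Product: 14 {(5R)-5-[(1S,2E)-5-[(2S,3S)-3-(hydroxymethyl)-2-methyloxiran-2-yl]-2-methyl-1-[(2-methylpropanoyl)oxy]pent-2-en-1-yl]-2-oxo-2,5-dihydrofuran-3-yl}methyl 2-methylpropanoate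
Conditions: Ti(OiPr)4 (10 mol%), L-(+)-diethyl tartrate (12 mol%), t-BuOOH (2 equiv), 4 Å MS, CH2Cl2, −20 °C
Reagents that add atoms: tert-butyl hydroperoxide, CC(C)(C)OO
Why: Sharpless asymmetric epoxidation acts only on the alkene of the free primary allylic alcohol and, with L-(+)-diethyl tartrate on this geraniol-type substrate, gives the (2S,3S)-epoxy alcohol, i.e. C4 (S) and C5 (S), under reagent control.

Step 9
Reactants: 14 the epoxy alcohol
Product: 15 {(5R)-5-[(1S,2E)-5-[(2S,3R)-3-formyl-2-methyloxiran-2-yl]-2-methyl-1-[(2-methylpropanoyl)oxy]pent-2-en-1-yl]-2-oxo-2,5-dihydrofuran-3-yl}methyl 2-methylpropanoate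
Conditions: Dess–Martin periodinane, pyridine, CH2Cl2, 0 °C → rt
Reagents that add atoms: none
Why: Dess–Martin oxidation takes the primary epoxy alcohol to the α,β-epoxy aldehyde under buffered conditions that leave the oxirane and its configuration intact (the descriptor at the aldehyde-bearing carbon changes only because the priorities change).

Step 10
Reactants: 15 the epoxy aldehyde
Product: 16 (1(10)E,4S,5S,6S,7S,8R,9S)-4,5-epoxy-6-hydroxy-9-[(2-methylpropanoyl)oxy]germacra-1(10),11(13)-dien-12,8-olide (CNP0220196.1)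
Conditions: Pd(PPh3)4 (10 mol%), InI (2.5 equiv), THF, 25 °C, 2 mM, syringe-pump addition of 15
Reagents that add atoms: none
Why: In this palladium-catalysed umpolung (Barbier-type) allylation, zerovalent palladium ionises the primary allylic isobutyrate and InI converts the π-allyl complex into an allylindium species that adds through ring carbon C7 to the aldehyde in a chair-like Zimmerman–Traxler transition state, which closes the ten-membered ring trans to the C8 substituent (C7 S), sets C6 (S) in the sense that matches the Felkin–Anh/Cornforth-preferred anti addition to the epoxy aldehyde, and moves the double bond to the exocyclic methylene.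

**Compound list**

1 | geraniol, (2E)-3,7-dimethylocta-2,6-dien-1-ol | CC(C)=CCC/C(C)=C/CO | starting material
2 | tert-butyl{[(2E)-3,7-dimethylocta-2,6-dien-1-yl]oxy}dimethylsilane | CC(C)=CCC/C(C)=C/CO[Si](C)(C)C(C)(C)C | intermediate
3 | (2E,6E)-8-{[tert-butyl(dimethyl)silyl]oxy}-2,6-dimethylocta-2,6-dien-1-ol | OC/C(C)=C/CC/C(C)=C/CO[Si](C)(C)C(C)(C)C | intermediate (not isolated)
4 | (2E,6E)-8-{[tert-butyl(dimethyl)silyl]oxy}-2,6-dimethylocta-2,6-dienal | O=C/C(C)=C/CC/C(C)=C/CO[Si](C)(C)C(C)(C)C | intermediate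
5 | furan-3-ylmethanol | OCc1ccoc1 | starting material
6 | lithium (2-lithiofuran-3-yl)methanolate | [Li]OCc1ccoc1[Li] | intermediate (not isolated)
7 | trimethyl{[2-(trimethylsilyl)furan-3-yl]methoxy}silane | C[Si](C)(C)OCc1ccoc1[Si](C)(C)C | intermediate (not isolated)
8 | [2-(trimethylsilyl)furan-3-yl]methanol | OCc1ccoc1[Si](C)(C)C | intermediate
9 | 3-(hydroxymethyl)furan-2(3H)-one (racemic, transient) | O=C1OC=CC1CO | intermediate (not isolated)
10 | 3-(hydroxymethyl)furan-2(5H)-one | O=C1OCC=C1CO | intermediate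
11 | (5R)-5-[(1S,2E,6E)-8-{[tert-butyl(dimethyl)silyl]oxy}-1-hydroxy-2,6-dimethylocta-2,6-dien-1-yl]-3-(hydroxymethyl)furan-2(5H)-one | CC(C)(C)[Si](C)(C)OC/C=C(C)/CC/C=C(\C)[C@H](O)[C@@H]1OC(=O)C(CO)=C1 | intermediate
12 | {(5R)-5-[(1S,2E,6E)-8-{[tert-butyl(dimethyl)silyl]oxy}-2,6-dimethyl-1-[(2-methylpropanoyl)oxy]octa-2,6-dien-1-yl]-2-oxo-2,5-dihydrofuran-3-yl}methyl 2-methylpropanoate | CC(C)(C)[Si](C)(C)OC/C=C(C)/CC/C=C(\C)[C@H](OC(=O)C(C)C)[C@@H]1OC(=O)C(COC(=O)C(C)C)=C1 | intermediate
13 | {(5R)-5-[(1S,2E,6E)-8-hydroxy-2,6-dimethyl-1-[(2-methylpropanoyl)oxy]octa-2,6-dien-1-yl]-2-oxo-2,5-dihydrofuran-3-yl}methyl 2-methylpropanoate | OC/C=C(C)/CC/C=C(\C)[C@H](OC(=O)C(C)C)[C@@H]1OC(=O)C(COC(=O)C(C)C)=C1 | intermediate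
14 | {(5R)-5-[(1S,2E)-5-[(2S,3S)-3-(hydroxymethyl)-2-methyloxiran-2-yl]-2-methyl-1-[(2-methylpropanoyl)oxy]pent-2-en-1-yl]-2-oxo-2,5-dihydrofuran-3-yl}methyl 2-methylpropanoate | OC[C@@H]1O[C@@]1(C)CC/C=C(\C)[C@H](OC(=O)C(C)C)[C@@H]1OC(=O)C(COC(=O)C(C)C)=C1 | intermediate
15 | {(5R)-5-[(1S,2E)-5-[(2S,3R)-3-formyl-2-methyloxiran-2-yl]-2-methyl-1-[(2-methylpropanoyl)oxy]pent-2-en-1-yl]-2-oxo-2,5-dihydrofuran-3-yl}methyl 2-methylpropanoate | O=C[C@@H]1O[C@@]1(C)CC/C=C(\C)[C@H](OC(=O)C(C)C)[C@@H]1OC(=O)C(COC(=O)C(C)C)=C1 | intermediate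
16 | (1(10)E,4S,5S,6S,7S,8R,9S)-4,5-epoxy-6-hydroxy-9-[(2-methylpropanoyl)oxy]germacra-1(10),11(13)-dien-12,8-olide | C=C1C(=O)O[C@@H]2[C@@H]1[C@H](O)[C@@H]1O[C@@]1(C)CC/C=C(\C)[C@@H]2OC(=O)C(C)C | target

**Step count**

Total: 10 steps (two 2-step branches, then 6 steps after they join). Longest linear sequence: 8 steps (geraniol → 16: steps 1, 2, 5, 6, 7, 8, 9, 10).

**Three steps most likely to fail, with fallbacks**

Step 5 (the proposed new vinylogous aldol addition). Risks are low conversion with the α-branched enal, 1,4-addition, and poor anti-selectivity or enantioselectivity with the free CH2OH donor. The fallback replaces soft enolisation by a preformed silyl dienolate and known chemistry. It sets out from 10, which is silylated (TMSCl, Et3N, CH2Cl2, 0 °C) to the 2-silyloxyfuran trimethyl[(3-{[(trimethylsilyl)oxy]methyl}furan-2-yl)oxy]silane F1. F1 and 4 are then combined under the known anti-selective organocatalytic vinylogous Mukaiyama aldol conditions (a cinchona-alkaloid thiourea used as its ammonium carboxylate salt, Et2O, −20 °C) to give the silylated adduct (5R)-5-[(1S,2E,6E)-8-{[tert-butyl(dimethyl)silyl]oxy}-2,6-dimethyl-1-[(trimethylsilyl)oxy]octa-2,6-dien-1-yl]-3-{[(trimethylsilyl)oxy]methyl}furan-2(5H)-one F2. Citric acid in MeOH at 0 °C removes both trimethylsilyl groups while the TBS ether stays, and the route is rejoined at 11.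

Step 10 (ring closure). Risks are oligomerisation, opening of the oxirane, ionisation of the C9 allylic ester, or the wrong C6 epimer. The fallback closes the ring before the epoxide exists. It sets out from 13, which MnO2 in CH2Cl2 oxidises to the enal {(5R)-5-[(1S,2E,6E)-2,6-dimethyl-1-[(2-methylpropanoyl)oxy]-8-oxoocta-2,6-dien-1-yl]-2-oxo-2,5-dihydrofuran-3-yl}methyl 2-methylpropanoate F3. The Pd(PPh3)4/InI high-dilution closure is then run on this enal, which has no oxirane, to give the macrocyclic allylic alcohol (1(10)E,4E,6R,7S,8R,9S)-6-hydroxy-9-[(2-methylpropanoyl)oxy]germacra-1(10),4,11(13)-trien-12,8-olide F4 (same spatial arrangement at C6 as in 16; the descriptor differs only through priorities). Hydroxyl-directed epoxidation (Ti(OiPr)4, L-(+)-diethyl tartrate, t-BuOOH, CH2Cl2, −20 °C) then gives 16. The ring bond C6–C7 must lie on the inner face of the C4=C5 bond, so metal-bound oxygen can only be delivered to the outer face from the rotamer that leads to the erythro (4S,5S) epoxy alcohol, which is also the matched sense for L-(+)-tartrate.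

Step 2 (allylic oxidation). Risks are incomplete conversion, over-oxidation, attack at the other alkene, or loss of the silyl group under the acidic selenium conditions. The fallback builds the enal by chain shortening and olefination. It sets out from 2, whose more electron-rich terminal alkene is cleaved selectively by ozone (1 equiv O3, CH2Cl2, −78 °C; Me2S) to (4E)-6-{[tert-butyl(dimethyl)silyl]oxy}-4-methylhex-4-enal F5. A Wittig reaction of F5 with the stabilised ylide 2-(triphenylphosphoranylidene)propanal (toluene, 90 °C) gives the (E)-enal, and the route is rejoined at 4.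

**Further compounds**

F1 | step 5 | trimethyl[(3-{[(trimethylsilyl)oxy]methyl}furan-2-yl)oxy]silane | C[Si](C)(C)OCc1ccoc1O[Si](C)(C)C
F2 | step 5 | (5R)-5-[(1S,2E,6E)-8-{[tert-butyl(dimethyl)silyl]oxy}-2,6-dimethyl-1-[(trimethylsilyl)oxy]octa-2,6-dien-1-yl]-3-{[(trimethylsilyl)oxy]methyl}furan-2(5H)-one | CC(C)(C)[Si](C)(C)OC/C=C(C)/CC/C=C(\C)[C@H](O[Si](C)(C)C)[C@@H]1OC(=O)C(CO[Si](C)(C)C)=C1
F3 | step 10 | {(5R)-5-[(1S,2E,6E)-2,6-dimethyl-1-[(2-methylpropanoyl)oxy]-8-oxoocta-2,6-dien-1-yl]-2-oxo-2,5-dihydrofuran-3-yl}methyl 2-methylpropanoate | O=C/C=C(C)/CC/C=C(\C)[C@H](OC(=O)C(C)C)[C@@H]1OC(=O)C(COC(=O)C(C)C)=C1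
F4 | step 10 | (1(10)E,4E,6R,7S,8R,9S)-6-hydroxy-9-[(2-methylpropanoyl)oxy]germacra-1(10),4,11(13)-trien-12,8-olide | C=C1C(=O)O[C@@H]2[C@@H]1[C@H](O)/C=C(\C)CC/C=C(\C)[C@@H]2OC(=O)C(C)C
F5 | step 2 | (4E)-6-{[tert-butyl(dimethyl)silyl]oxy}-4-methylhex-4-enal | O=CCC/C(C)=C/CO[Si](C)(C)C(C)(C)C
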